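**Retrosynthetic overview**

1. Target ⇐ hydroxyl-directed epoxidation of the (4Z)-allylic alcohol 32. C3–OH and C4=C5 come from a C3 ketone (dehydrogenation, then reduction), and the C8 ester from a C8 ketone.
2. Ten-membered ring ⇐ glycol cleavage of a temporary C3–C8 bond. C3 and C8, the two oxygen-bearing ring carbons that lie 1,6 across the ring, are the carbinol carbons of a ring-fusion 1,2-diol (21), so the medium ring is first built as two fused six-membered rings.
3. Butenolide plus carbocycle ⇐ intramolecular oxazole–alkyne Diels–Alder/retro-Diels–Alder of 13 (loss of MeCN), forming C6–C7 and C11–C12 together. The enabling feature: the lactone unit C6–O–C12(=O) is the C2–O1–C5(OEt) unit of a 5-ethoxyoxazole (made from alanine), and C7≡C11–C13 is a propiolate.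
4. 13 ⇐ p-benzoquinone monoketal 1 by asymmetric conjugate methylation (C10), reduction–Michael addition of crotonate (C4–C6), Rubottom oxidation (C3–O), oxazole formation and propiolate addition (C7, C11, C13).
5. Ring order: cyclohexane (from 1) → furan and cyclohexene together (step 8) → butenolide (step 12) → ten-membered ring by cleavage (step 14) → epoxide (step 22).

Key step: step 8

Remark: atoms carry the germacranolide numbers of the target (C1 ketone, C3 carbinol, C4/C5 epoxide, C6 lactone carbinol, C7=C11 butenolide alkene, C8 acyloxy carbon, C10 methyl-bearing carbon, C12 lactone carbonyl, C13 acetoxymethyl carbon); C3, C4 and C8 of the intermediates are temporary stereocentres that all end as sp2 carbons (C3 and C8 in step 14, C4 in step 19), so they are drawn without configuration and every diastereomer converges.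

**Route**

Step 1
Reactants: 1 4,4-dimethoxycyclohexa-2,5-dien-1-one
Product: 2 (5S)-4,4-dimethoxy-5-methylcyclohex-2-en-1-one
Conditions: Me2Zn, Cu(OTf)2 (cat.), BINOL-derived bis(1-phenylethyl)phosphoramidite (cat., enantiomer that gives 5S), toluene, −25 °C; aq NH4Cl
Reagents that add atoms: dimethylzinc, C[Zn]C
Why: Copper–phosphoramidite-catalysed asymmetric conjugate addition of a dialkylzinc to a quinone monoketal is a known desymmetrising Michael addition, and the ligand selects the alkene and face so that C10 is set as S.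

Step 2
Reactants: 2 (5S)-4,4-dimethoxy-5-methylcyclohex-2-en-1-one; 3 methyl (E)-but-2-enoate
Product: 5 methyl 3-[(4S)-5,5-dimethoxy-4-methyl-2-oxocyclohexyl]butanoate, via lithium enolate 4 (not isolated)
Conditions: L-Selectride, THF, −78 °C; then 3, −78 to −40 °C; aq NH4Cl
Reagents that add atoms: none
Why: Conjugate reduction–Michael sequence: hydride adds to the unsubstituted β-carbon so the enolate forms only toward C3, and its Michael addition to crotonate makes the C3–C4 bond (both new centres are temporary).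

Step 3
Reactants: 5 methyl 3-[(4S)-5,5-dimethoxy-4-methyl-2-oxocyclohexyl]butanoate
Product: 7 methyl 3-[(4S)-5,5-dimethoxy-4-methyl-2-oxo-1-(triethylsilyloxy)cyclohexyl]butanoate, via triethylsilyl enol ether 6 (not isolated)
Conditions: TESCl, Et3N, DMF, 80 °C; then mCPBA, NaHCO3, CH2Cl2, 0 °C
Reagents that add atoms: chlorotriethylsilane, CC[Si](Cl)(CC)CC; mCPBA, OOC(=O)c1cccc(Cl)c1
Why: Rubottom oxidation: the more substituted (thermodynamic) silyl enol ether, as for menthone-type 2-sec-alkylcyclohexanones, is epoxidised and rearranges with 1,4-silyl shift to the tertiary α-silyloxy ketone, the silyl group also blocking γ-lactonisation onto the ester.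

Step 4
Reactants: 7 methyl 3-[(4S)-5,5-dimethoxy-4-methyl-2-oxo-1-(triethylsilyloxy)cyclohexyl]butanoate
Product: 8 3-[(4S)-5,5-dimethoxy-4-methyl-2-oxo-1-(triethylsilyloxy)cyclohexyl]butanoic acid
Conditions: LiOH, THF/H2O, 0 °C to rt; aq NaH2PO4 to pH 5
Reagents that add atoms: lithium hydroxide, [Li+].[OH-]
Why: Ester saponification, to which the tertiary silyl ether and the ketal are stable in the cold.

Step 5
Reactants: 8 3-[(4S)-5,5-dimethoxy-4-methyl-2-oxo-1-(triethylsilyloxy)cyclohexyl]butanoic acid; 9 L-alanine ethyl ester hydrochloride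
Product: 10 ethyl N-{3-[(4S)-5,5-dimethoxy-4-methyl-2-oxo-1-(triethylsilyloxy)cyclohexyl]butanoyl}-L-alaninate
Conditions: DCC, HOBt, Et3N, CH2Cl2, 0 °C to rt
Reagents that add atoms: none
Why: Carbodiimide amide coupling through the HOBt active ester; the alanine centre is destroyed in step 6, so its integrity does not matter.

Step 6
Reactants: 10 ethyl N-{3-[(4S)-5,5-dimethoxy-4-methyl-2-oxo-1-(triethylsilyloxy)cyclohexyl]butanoyl}-L-alaninate
Product: 11 (5S)-2-[1-(5-ethoxy-4-methyl-1,3-oxazol-2-yl)propan-2-yl]-4,4-dimethoxy-5-methyl-2-(triethylsilyloxy)cyclohexan-1-one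
Conditions: PPh3, I2, Et3N, CH2Cl2, 0 °C to rt
Reagents that add atoms: none
Why: Robinson–Gabriel-type cyclodehydration of an N-acyl α-amino ester gives the 5-ethoxyoxazole, in which the amide carbon is C6 and the ester carbon, still carrying OEt, is C12.

Step 7
Reactants: 11 (5S)-2-[1-(5-ethoxy-4-methyl-1,3-oxazol-2-yl)propan-2-yl]-4,4-dimethoxy-5-methyl-2-(triethylsilyloxy)cyclohexan-1-one; 12 methyl prop-2-ynoate
Product: 13 methyl 3-{(5S)-2-[1-(5-ethoxy-4-methyl-1,3-oxazol-2-yl)propan-2-yl]-1-hydroxy-4,4-dimethoxy-5-methyl-2-(triethylsilyloxy)cyclohexyl}prop-2-ynoate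
Conditions: 12, LiHMDS, THF, −78 °C; then 11, −78 °C; aq NH4Cl
Reagents that add atoms: none
Why: 1,2-Addition of the lithium acetylide of methyl propiolate to the ketone gives the tertiary propargylic carbinol; C8 is a temporary centre and either configuration relative to C3 can cyclise.

Step 8
Reactants: 13 methyl 3-{(5S)-2-[1-(5-ethoxy-4-methyl-1,3-oxazol-2-yl)propan-2-yl]-1-hydroxy-4,4-dimethoxy-5-methyl-2-(triethylsilyloxy)cyclohexyl}prop-2-ynoate
Product: 15 (10S)-tricyclic methyl 2-ethoxyfuran-3-carboxylate (C8-OH; C3-OSiEt3; C1 dimethyl ketal), via oxazabicycloheptadiene cycloadduct 14 (not isolated)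
Conditions: toluene (high dilution), BHT (cat.), sealed tube, 140 °C
Reagents that add atoms: none
Why: Thermal intramolecular [4+2] cycloaddition of the 5-ethoxyoxazole (azadiene C6=N–C=C12) with the tethered ynoate gives the 7-oxa-2-azabicyclo[2.2.1]heptadiene 14, which loses acetonitrile by retro-[4+2] and aromatises to the 2-ethoxyfuran; the closest known reaction type is the Kondrat'eva-type oxazole–alkyne Diels–Alder/retro-Diels–Alder used intramolecularly on acetylenic oxazoles to make fused furans and masked butenolides. The carbocycle C3–C4–C5–C6–C7–C8 closes as a six-membered ring in the normal type 1 intramolecular mode through the four-atom tether C5–C4–C3–C8, and the furan ring (O, C6, C7, C11, C12) is what is left of the bicycle after cycloreversion. No stereocentre is created, since C6, C7, C11 and C12 are all sp2 in 15, so the mixture at the temporary centres C3, C4 and C8 is of no consequence. The step needs regioselectivity (C6 to C7, C12 to C11), which the tether enforces and which matches the electronic preference of a 5-alkoxyoxazole (its C2 terminus bonds to the β-carbon of the ynoate). It also needs loss of MeCN rather than reversion, which aromatisation to the furan secures. The fully substituted carbinol carbons C3 and C8 in the tether (Thorpe–Ingold effect) and the ester activation of the alkyne should let it run at about 140 °C.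

Step 9
Reactants: 15 (10S)-tricyclic methyl 2-ethoxyfuran-3-carboxylate (C8-OH; C3-OSiEt3; C1 dimethyl ketal)
Product: 16 (10S)-tricyclic 2-ethoxy-3-(hydroxymethyl)furan (C8-OH; C3-OSiEt3; C1 dimethyl ketal)
Conditions: DIBAL-H, CH2Cl2, −78 to −20 °C; Rochelle salt
Reagents that add atoms: none
Why: Hydride reduction of the C13 ester (a vinylogous carbonate) to the primary alcohol; ketal, silyl ether and ethoxyfuran are not reduced.

Step 10
Reactants: 16 (10S)-tricyclic 2-ethoxy-3-(hydroxymethyl)furan (C8-OH; C3-OSiEt3; C1 dimethyl ketal)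
Product: 17 (10S)-tricyclic 3-(acetoxymethyl)-2-ethoxyfuran (C8-OH; C3-OSiEt3; C1 dimethyl ketal)
Conditions: Ac2O, pyridine, CH2Cl2, 0 °C; used without chromatography
Reagents that add atoms: acetic anhydride, CC(=O)OC(C)=O
Why: Selective acetylation of the only primary hydroxyl, the tertiary C8 carbinol being inert under these conditions.

Step 11
Reactants: 17 (10S)-tricyclic 3-(acetoxymethyl)-2-ethoxyfuran (C8-OH; C3-OSiEt3; C1 dimethyl ketal)
Product: 18 (10S)-bicyclic ethyl (Z)-2-(acetoxymethyl)-2-(2-oxocyclohexylidene)acetate (C6 ketone; C12 ethyl ester; C8-OH; C3-OSiEt3)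
Conditions: mCPBA (1 equiv), NaHCO3, CH2Cl2, −40 °C
Reagents that add atoms: mCPBA, OOC(=O)c1cccc(Cl)c1
Why: Peracid oxidative ring opening of a 2-alkoxyfuran to the cis-4-oxo-2-enoate unmasks C6 as a ketone and C12 as the ester, the Z geometry being fixed by the furan.

Step 12
Reactants: 18 (10S)-bicyclic ethyl (Z)-2-(acetoxymethyl)-2-(2-oxocyclohexylidene)acetate (C6 ketone; C12 ethyl ester; C8-OH; C3-OSiEt3)
Product: 20 (6R,10S)-tricyclic 13-acetoxy-7(11)-en-12,6-olide (C8-OH; C3-OSiEt3; C1 dimethyl ketal), via hydroxy ester 19 (not isolated)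
Conditions: (S)-2-methyl-CBS-oxazaborolidine (cat.), BH3·SMe2, THF, −30 °C; MeOH; then PPTS (cat.), CH2Cl2, rt
Reagents that add atoms: none
Why: Corey–Bakshi–Shibata reduction of the cyclic alkylidene ketone under reagent control (alkylidene C7 as large group, C5 methylene as small) sets C6 (6R here, the arrangement that is 6S in the target), and the cis hydroxy ester lactonises to the butenolide.

Step 13
Reactants: 20 (6R,10S)-tricyclic 13-acetoxy-7(11)-en-12,6-olide (C8-OH; C3-OSiEt3; C1 dimethyl ketal)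
Product: 21 (6R,10S)-tricyclic 13-acetoxy-7(11)-en-12,6-olide 3,8-diol (C1 dimethyl ketal)
Conditions: Et3N·3HF, MeCN, rt to 40 °C
Reagents that add atoms: none
Why: Near-neutral fluoride desilylation frees the tertiary C3 hydroxyl without touching the ketal, the acetate or the base-sensitive butenolide.

Step 14
Reactants: 21 (6R,10S)-tricyclic 13-acetoxy-7(11)-en-12,6-olide 3,8-diol (C1 dimethyl ketal)
Product: 22 (6R,10S)-13-acetoxy-1,1-dimethoxy-3,8-dioxogermacr-7(11)-en-12,6-olide
Conditions: Pb(OAc)4, pyridine, CH2Cl2, 0 °C to rt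
Reagents that add atoms: none
Why: Criegee glycol cleavage of the ring-fusion 1,2-diol breaks the temporary C3–C8 bond and opens the bicycle to the ten-membered 1,6-diketone, and in pyridine cis- and trans-diols are both cleaved, so all diol diastereomers converge.

Step 15
Reactants: 22 (6R,10S)-13-acetoxy-1,1-dimethoxy-3,8-dioxogermacr-7(11)-en-12,6-olide
Product: 23 (6R,8S,10S)-13-acetoxy-8-hydroxy-1,1-dimethoxy-3-oxogermacr-7(11)-en-12,6-olide
Conditions: (R)-2-methyl-CBS-oxazaborolidine (0.3 equiv), catecholborane (1.2 equiv), toluene, −78 °C; MeOH, aq NaHCO3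
Reagents that add atoms: none
Why: Corey–Bakshi–Shibata reduction with catecholborane at low temperature should reduce the activated alkenyl ketone C8 faster than the dialkyl ketone C3 and, with the (R)-catalyst (alkenyl C7 large, C9 small), give 8S.

Step 16
Reactants: 24 4-methylfuran-2(5H)-one
Product: 27 allyl (Z)-4-acetoxy-3-methylbut-2-enoate, via potassium carboxylate 25 (not isolated), via allyl hydroxy ester 26 (not isolated)
Conditions: KOH (1 equiv), H2O/MeOH, rt, evaporate; allyl bromide, DMF, 0 °C; then Ac2O, pyridine, DMAP (cat.), 0 °C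
Reagents that add atoms: potassium hydroxide, [K+].[OH-]; allyl bromide, C=CCBr; acetic anhydride, CC(=O)OC(C)=O
Why: Lactone saponification, carboxylate O-alkylation and acetylation in one pot trap the ring-opened Z hydroxy acid before it can relactonise, so the Z geometry of the butenolide is carried into the side chain.

Step 17
Reactants: 27 allyl (Z)-4-acetoxy-3-methylbut-2-enoate
Product: 28 (Z)-4-acetoxy-3-methylbut-2-enoic acid
Conditions: Pd(PPh3)4 (cat.), morpholine, THF, rt
Reagents that add atoms: none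
Why: Tsuji–Trost deallylation with an amine allyl scavenger releases the acid under neutral conditions that keep the Z alkene and the acetate.

Step 18
Reactants: 23 (6R,8S,10S)-13-acetoxy-8-hydroxy-1,1-dimethoxy-3-oxogermacr-7(11)-en-12,6-olide; 28 (Z)-4-acetoxy-3-methylbut-2-enoic acid
Product: 29 (6R,8S,10S)-13-acetoxy-8-[(Z)-4-acetoxy-3-methylbut-2-enoyloxy]-1,1-dimethoxy-3-oxogermacr-7(11)-en-12,6-olide
Conditions: DCC, DMAP (cat.), CH2Cl2, 0 °C
Reagents that add atoms: none
Why: Steglich esterification of the only free hydroxyl in the molecule, so no protecting group is needed.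

Step 19
Reactants: 29 (6R,8S,10S)-13-acetoxy-8-[(Z)-4-acetoxy-3-methylbut-2-enoyloxy]-1,1-dimethoxy-3-oxogermacr-7(11)-en-12,6-olide
Product: 30 (4Z,6R,8S,10S)-13-acetoxy-8-[(Z)-4-acetoxy-3-methylbut-2-enoyloxy]-1,1-dimethoxy-3-oxogermacra-4,7(11)-dien-12,6-olide
Conditions: IBX, 4-methoxypyridine N-oxide, DMSO, rt to 40 °C
Reagents that add atoms: none
Why: IBX dehydrogenation of the C3 ketone through its enol gives the enone; C2 cannot be desaturated because C1 carries no hydrogen, and the ten-membered ring should favour the endocyclic ring-cis (Z) enone.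

Step 20
Reactants: 30 (4Z,6R,8S,10S)-13-acetoxy-8-[(Z)-4-acetoxy-3-methylbut-2-enoyloxy]-1,1-dimethoxy-3-oxogermacra-4,7(11)-dien-12,6-olide
Product: 31 (3S,4Z,6R,8S,10S)-13-acetoxy-8-[(Z)-4-acetoxy-3-methylbut-2-enoyloxy]-3-hydroxy-1,1-dimethoxygermacra-4,7(11)-dien-12,6-olide
Conditions: (R)-2-methyl-CBS-oxazaborolidine (0.3 equiv), catecholborane, toluene, −78 °C; MeOH, aq NaHCO3
Reagents that add atoms: none
Why: Corey–Bakshi–Shibata 1,2-reduction of the α-methyl enone with the (R)-catalyst (alkenyl C4 large, C2 methylene small) sets C3 as S.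

Step 21
Reactants: 31 (3S,4Z,6R,8S,10S)-13-acetoxy-8-[(Z)-4-acetoxy-3-methylbut-2-enoyloxy]-3-hydroxy-1,1-dimethoxygermacra-4,7(11)-dien-12,6-olide
Product: 32 (3S,4Z,6R,8S,10S)-13-acetoxy-8-[(Z)-4-acetoxy-3-methylbut-2-enoyloxy]-3-hydroxy-1-oxogermacra-4,7(11)-dien-12,6-olide
Conditions: PPTS, acetone/H2O, rt
Reagents that add atoms: water, O
Why: Mild acid-catalysed hydrolysis of the dimethyl ketal unveils the C1 ketone under conditions too gentle to dehydrate the β-hydroxy ketone or ionise the allylic alcohol.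

Step 22
Reactants: 32 (3S,4Z,6R,8S,10S)-13-acetoxy-8-[(Z)-4-acetoxy-3-methylbut-2-enoyloxy]-3-hydroxy-1-oxogermacra-4,7(11)-dien-12,6-olide
Product: 33 CNP0232076.1 (3S,4R,5S,6S,8S,10S)
Conditions: mCPBA, NaHCO3, CH2Cl2, 0 °C
Reagents that add atoms: mCPBA, OOC(=O)c1cccc(Cl)c1
Why: Hydroxyl-directed (Henbest) peracid epoxidation of the Z-allylic alcohol: allylic 1,3-strain and hydrogen bonding deliver oxygen syn to the C3 hydroxyl, giving the cis-epoxide 4R,5S, while the electron-poor butenolide and enoate alkenes do not react.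

**Compound list**

1 | 4,4-dimethoxycyclohexa-2,5-dien-1-one | COC1(OC)C=CC(=O)C=C1 | starting material
2 | (5S)-4,4-dimethoxy-5-methylcyclohex-2-en-1-one | O=C1C=CC(OC)(OC)[C@@H](C)C1 | intermediate
3 | methyl (E)-but-2-enoate | C/C=C/C(=O)OC | starting material
4 | lithium (5S)-4,4-dimethoxy-5-methylcyclohex-1-en-1-olate | [Li]OC1=CCC(OC)(OC)[C@@H](C)C1 | intermediate
5 | methyl 3-[(4S)-5,5-dimethoxy-4-methyl-2-oxocyclohexyl]butanoate (C3/C4 epimers) | COC(=O)CC(C)C1CC(OC)(OC)[C@@H](C)CC1=O | intermediate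
6 | methyl 3-[(4S)-5,5-dimethoxy-4-methyl-2-(triethylsilyloxy)cyclohex-1-en-1-yl]butanoate | COC(=O)CC(C)C1=C(O[Si](CC)(CC)CC)C[C@H](C)C(OC)(OC)C1 | intermediate
7 | methyl 3-[(4S)-5,5-dimethoxy-4-methyl-2-oxo-1-(triethylsilyloxy)cyclohexyl]butanoate | COC(=O)CC(C)C1(O[Si](CC)(CC)CC)CC(OC)(OC)[C@@H](C)CC1=O | intermediate
8 | 3-[(4S)-5,5-dimethoxy-4-methyl-2-oxo-1-(triethylsilyloxy)cyclohexyl]butanoic acid | OC(=O)CC(C)C1(O[Si](CC)(CC)CC)CC(OC)(OC)[C@@H](C)CC1=O | intermediate
9 | L-alanine ethyl ester hydrochloride | CCOC(=O)[C@H](C)N.Cl | starting material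
10 | ethyl N-{3-[(4S)-5,5-dimethoxy-4-methyl-2-oxo-1-(triethylsilyloxy)cyclohexyl]butanoyl}-L-alaninate | CCOC(=O)[C@H](C)NC(=O)CC(C)C1(O[Si](CC)(CC)CC)CC(OC)(OC)[C@@H](C)CC1=O | intermediate
11 | (5S)-2-[1-(5-ethoxy-4-methyl-1,3-oxazol-2-yl)propan-2-yl]-4,4-dimethoxy-5-methyl-2-(triethylsilyloxy)cyclohexan-1-one | CCOc1oc(CC(C)C2(O[Si](CC)(CC)CC)CC(OC)(OC)[C@@H](C)CC2=O)nc1C | intermediate
12 | methyl prop-2-ynoate | C#CC(=O)OC | starting material
13 | methyl 3-{(5S)-2-[1-(5-ethoxy-4-methyl-1,3-oxazol-2-yl)propan-2-yl]-1-hydroxy-4,4-dimethoxy-5-methyl-2-(triethylsilyloxy)cyclohexyl}prop-2-ynoate | CCOc1oc(CC(C)C2(O[Si](CC)(CC)CC)CC(OC)(OC)[C@@H](C)CC2(O)C#CC(=O)OC)nc1C | intermediate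
14 | 7-oxa-2-azabicyclo[2.2.1]hepta-2,5-diene cycloadduct of 13 | CCOC12OC3(N=C1C)C(=C2C(=O)OC)C1(O)C[C@H](C)C(OC)(OC)CC1(O[Si](CC)(CC)CC)C(C)C3 | intermediate
15 | (10S)-tricyclic methyl 2-ethoxyfuran-3-carboxylate; furan fused at C6–C7 to the new cyclohexene, which is fused at C3–C8 to the ketal cyclohexane; C8-OH, C3-OSiEt3 | CCOc1oc2c(c1C(=O)OC)C1(O)C[C@H](C)C(OC)(OC)CC1(O[Si](CC)(CC)CC)C(C)C2 | intermediate
16 | C13 primary alcohol of 15 (2-ethoxy-3-hydroxymethylfuran) | CCOc1oc2c(c1CO)C1(O)C[C@H](C)C(OC)(OC)CC1(O[Si](CC)(CC)CC)C(C)C2 | intermediate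
17 | C13 acetate of 16 | CCOc1oc2c(c1COC(C)=O)C1(O)C[C@H](C)C(OC)(OC)CC1(O[Si](CC)(CC)CC)C(C)C2 | intermediate
18 | ring-opened (Z)-keto enoate: C6 ketone, C12 ethyl ester, C8-OH, C3-OSiEt3 | CCOC(=O)/C(COC(C)=O)=C1/C2(O)C[C@H](C)C(OC)(OC)CC2(O[Si](CC)(CC)CC)C(C)CC1=O | intermediate
19 | (6R)-hydroxy ester from reduction of 18 | CCOC(=O)/C(COC(C)=O)=C1/C2(O)C[C@H](C)C(OC)(OC)CC2(O[Si](CC)(CC)CC)C(C)C[C@H]1O | intermediate
20 | (6R,10S)-tricyclic 13-acetoxy-7(11)-en-12,6-olide, C8-OH, C3-OSiEt3, C1 dimethyl ketal | CC(=O)OCC1=C2C3(O)C[C@H](C)C(OC)(OC)CC3(O[Si](CC)(CC)CC)C(C)C[C@H]2OC1=O | intermediate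
21 | (6R,10S)-tricyclic 13-acetoxy-7(11)-en-12,6-olide 3,8-diol, C1 dimethyl ketal | CC(=O)OCC1=C2C3(O)C[C@H](C)C(OC)(OC)CC3(O)C(C)C[C@H]2OC1=O | intermediate
22 | (6R,10S)-13-acetoxy-1,1-dimethoxy-3,8-dioxogermacr-7(11)-en-12,6-olide | CC(=O)OCC1=C2C(=O)C[C@H](C)C(OC)(OC)CC(=O)C(C)C[C@H]2OC1=O | intermediate
23 | (6R,8S,10S)-13-acetoxy-8-hydroxy-1,1-dimethoxy-3-oxogermacr-7(11)-en-12,6-olide | CC(=O)OCC1=C2[C@@H](O)C[C@H](C)C(OC)(OC)CC(=O)C(C)C[C@H]2OC1=O | intermediate
24 | 4-methylfuran-2(5H)-one | CC1=CC(=O)OC1 | starting material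
25 | potassium (Z)-4-hydroxy-3-methylbut-2-enoate | [K+].[O-]C(=O)/C=C(/C)CO | intermediate
26 | allyl (Z)-4-hydroxy-3-methylbut-2-enoate | C=CCOC(=O)/C=C(/C)CO | intermediate
27 | allyl (Z)-4-acetoxy-3-methylbut-2-enoate | C=CCOC(=O)/C=C(/C)COC(C)=O | intermediate
28 | (Z)-4-acetoxy-3-methylbut-2-enoic acid | OC(=O)/C=C(/C)COC(C)=O | intermediate
29 | (6R,8S,10S)-13-acetoxy-8-[(Z)-4-acetoxy-3-methylbut-2-enoyloxy]-1,1-dimethoxy-3-oxogermacr-7(11)-en-12,6-olide | CC(=O)OCC1=C2[C@@H](OC(=O)/C=C(/C)COC(C)=O)C[C@H](C)C(OC)(OC)CC(=O)C(C)C[C@H]2OC1=O | intermediate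
30 | (4Z,6R,8S,10S)-4-en-3-one of 29 | CC(=O)OCC1=C2[C@@H](OC(=O)/C=C(/C)COC(C)=O)C[C@H](C)C(OC)(OC)CC(=O)/C(C)=C\[C@H]2OC1=O | intermediate
31 | (3S,4Z,6R,8S,10S)-3-hydroxy-4-ene, C1 dimethyl ketal | CC(=O)OCC1=C2[C@@H](OC(=O)/C=C(/C)COC(C)=O)C[C@H](C)C(OC)(OC)C[C@H](O)/C(C)=C\[C@H]2OC1=O | intermediate
32 | (3S,4Z,6R,8S,10S)-3-hydroxy-4-en-1-one | CC(=O)OCC1=C2[C@@H](OC(=O)/C=C(/C)COC(C)=O)C[C@H](C)C(=O)C[C@H](O)/C(C)=C\[C@H]2OC1=O | intermediate
33 | CNP0232076.1 | CC(=O)OCC1=C2[C@@H](OC(=O)/C=C(/C)COC(C)=O)C[C@H](C)C(=O)C[C@H](O)[C@@]3(C)O[C@H]3[C@H]2OC1=O | target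

**Step count and risks**

Total step count: 22. Longest linear sequence: 20 steps (steps 1–15 and 18–22; steps 16–17 make the side-chain acid).

Steps most likely to fail:

Step 8. The cycloaddition of the crowded, doubly carbinol-substituted tether may be slower than thermal loss of the propiolate unit (retro-alkynylation) or dehydration of the tertiary carbinol. The fallback replaces the oxazole route to the butenolide by a hetero-Pauson–Khand reaction and sets out from 7. The lithium acetylide of tert-butyldimethyl(prop-2-ynyloxy)silane is added to the ketone of 7 to give the silyl-protected propargylic carbinol ester F1. DIBAL-H at −78 °C reduces the methyl ester to the ynal F2. Mo(CO)6 and DMSO in toluene at 100 °C close the cyclohexene and the butenolide from aldehyde, alkyne and CO to give the bis-silylated tricyclic butenolide F3; C6 then rests on substrate control, and the 6R epimer is carried on. Et3N·3HF removes both silyl groups to give the triol F4, and acetylation of its primary hydroxyl with Ac2O/pyridine returns to the route at 21.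

Step 15. The reduction may not discriminate well enough between the C8 and C3 ketones, or the medium ring may override the catalyst at C8. The fallback sets out from 22 and uses a Luche reduction (NaBH4, CeCl3, MeOH, −78 °C), which is selective for the conjugated ketone and controlled by the ring. If it gives the 8S alcohol, this is 23 itself. If it gives the 8R alcohol F5, Mitsunobu esterification of F5 with acid 28 (PPh3, DIAD) inverts C8 while installing the ester and returns to the route at 29.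

Step 19. The dehydrogenation may give the exocyclic methylene ketone or the E enone, or oxidise elsewhere. The fallback sets out from 29. PhSeCl in EtOAc selenenylates the more substituted enol to give the α-phenylselanyl ketone F6. H2O2/pyridine at 0 °C then gives the selenoxide, whose syn-elimination toward C5 returns to the route at 30.

**Further compounds**

F1 | step 8 | methyl 3-[(4S)-2-hydroxy-2-[3-(tert-butyldimethylsilyloxy)prop-1-ynyl]-5,5-dimethoxy-4-methyl-1-(triethylsilyloxy)cyclohexyl]butanoate | COC(=O)CC(C)C1(O[Si](CC)(CC)CC)CC(OC)(OC)[C@@H](C)CC1(O)C#CCO[Si](C)(C)C(C)(C)C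
F2 | step 8 | 3-[(4S)-2-hydroxy-2-[3-(tert-butyldimethylsilyloxy)prop-1-ynyl]-5,5-dimethoxy-4-methyl-1-(triethylsilyloxy)cyclohexyl]butanal | O=CCC(C)C1(O[Si](CC)(CC)CC)CC(OC)(OC)[C@@H](C)CC1(O)C#CCO[Si](C)(C)C(C)(C)C
F3 | step 8 | (6R,10S)-tricyclic 13-(tert-butyldimethylsilyloxy)-7(11)-en-12,6-olide, C8-OH, C3-OSiEt3, C1 dimethyl ketal | CC(C)(C)[Si](C)(C)OCC1=C2C3(O)C[C@H](C)C(OC)(OC)CC3(O[Si](CC)(CC)CC)C(C)C[C@H]2OC1=O
F4 | step 8 | (6R,10S)-tricyclic 13-hydroxy-7(11)-en-12,6-olide 3,8-diol, C1 dimethyl ketal | OCC1=C2C3(O)C[C@H](C)C(OC)(OC)CC3(O)C(C)C[C@H]2OC1=O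
F5 | step 15 | (6R,8R,10S)-13-acetoxy-8-hydroxy-1,1-dimethoxy-3-oxogermacr-7(11)-en-12,6-olide | CC(=O)OCC1=C2[C@H](O)C[C@H](C)C(OC)(OC)CC(=O)C(C)C[C@H]2OC1=O
F6 | step 19 | 4-(phenylselanyl) derivative of 29 | CC(=O)OCC1=C2[C@@H](OC(=O)/C=C(/C)COC(C)=O)C[C@H](C)C(OC)(OC)CC(=O)C(C)([Se]c3ccccc3)C[C@H]2OC1=O
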